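The trap in a row like this was to read more partner as more bis adduct, as if the product stayed once made.

| flask | substrate | partner | remark | time |
|---|---|---|---|---|
| east | 0.20 M | 0.45 equiv | run made earlier |  |
| south-west | 0.20 M | 6.2 equiv | run made earlier |  |
| epsilon | 0.20 M | 0.600 equiv |  | 2.5 min |
| eta | 0.20 M | 1.20 equiv |  | 2.5 min |
| delta | 0.20 M | 2.00 equiv |  | 2.5 min |
| zeta | 0.20 M | 4.00 equiv |  | 2.5 min |
| beta | 0.20 M | 8.00 equiv |  | 2.5 min |

- east (time / s: bis adduct / %, substrate / %): 10.0: 0, 93; 25.0: 3, 93; 50.0: 2, 83; 80.0: 5, 76; 120: 8, 71
- south-west (time / s: bis adduct / %, substrate / %): 10.0: 24, 50; 25.0: 61, 21; 50.0: 84, 3; 80.0: 86, 4; 120: 79, 1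

(standard deviation of a reading: 1.5 percentage points)

- "hardly changes" means that all values lie within two and a half points (for a concentration: within two and a half percent of the largest)

- amount of bis adduct at the end, in percent of the substrate charged for epsilon, eta, delta, zeta, beta, in this order
- how that number moves from the first to the last of them (falls, then rises / rises all the way / rises, then falls / hardly changes / falls all the way)

How fast was bis adduct made? In the south-west run I treated the substrate decay as pseudo-first-order, and the readings at 10.0 s and 25.0 s gave a time constant of 17.3 s. That was shorter than the 2.5 min asked for, so I asked what the rest of the time did.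

Did bis adduct last? In the south-west run the bis adduct reading fell from 86% at 80.0 s to 79% at 120 s, a drop of 7 percentage points against a scatter of 1.5 points per reading, so I took it as real. Read as a decay, these two readings gave 471 s for the loss time, the time constant of bis adduct once made, in the south-west run.

How did that move with the charge? I assumed, unproven, that both clocks ran in proportion to partner, and that the loss ran on the partner left after two had gone into each bis adduct. Beta's loss time then came to 5.50 min and zeta's to 16.5 min. After a making delay of 13.4 s, I reckoned that beta kept 66.1% of its bis adduct. After 26.8 s, I reckoned that zeta kept 88.3%. The partner charged to epsilon allowed at most 30.0% of bis adduct, so I expected the row to rise from epsilon and to fall from zeta to beta.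

The forecast gave 14.5%, 38.5%, 69%, 86% and 67%, with the shape "rises, then falls", reasoning that “bis is slowly lost”.

The flasks gave 13.0%, 35.8%, 63.9%, 86.5% and 68.6%: rises, then falls.

    substrate + partner → first product + by-product (k = 0.0610 M⁻¹ s⁻¹)
    partner + first product → bis adduct + by-product (k = 0.105 M⁻¹ s⁻¹)
    partner + bis adduct → tris adduct + by-product (k = 0.00243 M⁻¹ s⁻¹)
    crystals ⇌ by-product, rate k4*(cs4 - [by-product]) while solid is left; crystals form when [by-product] > cs4 (solubility = 0.0880 M, k = 0.435 s⁻¹)

In beta, the reckoned loss time of 5.50 min stood against a run of 2.5 min, and bis adduct went from 83.9% at 1.25 min to 68.6% at 2.50 min, with tris adduct at 31.4%; the loss time gave 66.8%. In zeta, starting from 86.5% at 2.50 min, the reckoned loss time of 16.5 min gave 22.1% at 25.0 min, where the flask held 32.4% of bis adduct and partner had gone from 48.3% to 33.1% of its charge.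

The data were generated by integration with constants of no real substance; the scatter is artificial.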